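**Plan**
- Retrosynthesis: the two O-benzyl groups and the saturated bridge go back to a bis(benzyl ether) stilbene, then the C3 O–Me bond is cut; ring A is opened at C6–C1 (aldol retron) to a linear styryl 1,3,5-triketone.
- The triketone is cut between the cinnamoyl carbonyl and its neighbouring CH2 (dianion acylation), then at the two ArCH2–C bonds to acetylacetone.
- Forward: C3-benzylation and γ-benzylation of acetylacetone, acylation with a 3-methoxycinnamoyl Weinreb amide, base-mediated closure of ring A (the only ring formed), O-methylation, hydrogenation.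
- Enabling feature: ring A (C1 bridge carbon, C2–H, C3–OMe, C4–benzyl, C5–OH, C6–benzyl) carries oxygen on C3 and C5 and none on C1. This is the pattern of a folded triketide whose C1 carbonyl is consumed by aldol dehydration.
- Stereochemistry: the target has none; the E-olefin of the cinnamic acid is carried through and hydrogenated in the last step.

Key step: step 5

Remark: the target has no stereocentre or stereogenic axis, so it is achiral and needs no enantiocontrol; ring A numbering (C1 bridge, C2 H, C3 OMe, C4 benzyl, C5 OH, C6 benzyl) is also used for the chain carbons of the open precursor that become these atoms.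

**Route**

Step 1
Reactants: 1 acetylacetone (pentane-2,4-dione); 2 4-(benzyloxy)benzyl bromide
Product: 3 3-[4-(benzyloxy)benzyl]pentane-2,4-dione
Conditions: 1 (3 equiv), K2CO3 (1.2 equiv), acetone, reflux
Reagents that add atoms: none
Why: C-alkylation of a β-diketone potassium enolate with a benzylic bromide is standard, excess diketone suppresses double alkylation, and the aprotic solvent avoids retro-Claisen deacetylation.

Step 2
Reactants: 3 3-[4-(benzyloxy)benzyl]pentane-2,4-dione; 2 4-(benzyloxy)benzyl bromide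
Product: 5 3-[4-(benzyloxy)benzyl]-6-[4-(benzyloxy)phenyl]hexane-2,4-dione, via dilithiated diketone 4 (not isolated)
Conditions: LDA (2.05 equiv), THF, −78 → 0 °C; then 2 (1.0 equiv), 0 °C → rt; 1 M HCl
Reagents that add atoms: none
Why: γ-Alkylation of a β-diketone 1,3-dianion occurs only at the more basic terminal carbanion, and because the two methyl termini of 3 are equivalent a single product should result.

Step 3
Reactants: 6 (E)-3-methoxycinnamic acid
Product: 8 (E)-N-methoxy-3-(3-methoxyphenyl)-N-methylprop-2-enamide, via acyl imidazole 7 (not isolated)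
Conditions: CDI (1.2 equiv), CH2Cl2, rt; then MeNH(OMe)·HCl (1.3 equiv), rt
Reagents that add atoms: N,O-dimethylhydroxylamine hydrochloride, CNOC.Cl; 1,1'-carbonyldiimidazole, O=C(n1ccnc1)n1ccnc1 (its imidazole ring is carried only by 7)
Why: Weinreb amide formation by CDI activation and aminolysis is a routine acyl substitution that leaves the E-olefin untouched.

Step 4
Reactants: 5 3-[4-(benzyloxy)benzyl]-6-[4-(benzyloxy)phenyl]hexane-2,4-dione; 8 (E)-N-methoxy-3-(3-methoxyphenyl)-N-methylprop-2-enamide
Product: 10 (E)-9-[4-(benzyloxy)phenyl]-6-[4-(benzyloxy)benzyl]-1-(3-methoxyphenyl)non-1-ene-3,5,7-trione, via dilithiated diketone 9 (not isolated)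
Conditions: 5 (1.5 equiv), LDA (3.2 equiv), THF, −78 → −20 °C; then 8 (1.0 equiv), −78 → 0 °C; AcOH, −78 °C
Reagents that add atoms: none
Why: Weinreb ketone synthesis with a β-diketone 1,3-dianion: the second, kinetic deprotonation should occur at the methyl group and not at the CH2 of the arylethyl arm, the hard terminal carbanion adds 1,2 to the amide, and the chelated tetrahedral adduct persists until the quench so that the more acidic triketone does not meet unreacted dianion.

Step 5
Reactants: 10 (E)-9-[4-(benzyloxy)phenyl]-6-[4-(benzyloxy)benzyl]-1-(3-methoxyphenyl)non-1-ene-3,5,7-trione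
Product: 12 (E)-2,4-bis[4-(benzyloxy)benzyl]-5-[2-(3-methoxyphenyl)ethenyl]benzene-1,3-diol, via cyclic ketol 11 (not isolated)
Conditions: KOH (1 M in H2O/1,4-dioxane 1:1, excess), degassed, 0.02 M, rt → 60 °C; then 1 M HCl
Reagents that add atoms: none
Why: In strong base 10 rests as the C2,C4-dienolate, which equilibrates by proton transfer with a minor dianion deprotonated at C4 and C6; in that tautomer the C1 styryl ketone is un-ionised and is attacked by the C6 carbanion to give ketol 11, which loses hydroxide (E1cB) and enolises twice to the resorcinol, an irreversible exit. The closest known reactions are the alkali-mediated aldol cyclisation of heptane-2,4,6-trione to orcinol and the aldol aromatisation of 3,5,7-triketo acids to resorcylic acids. Ring A closes in a 6-(enolendo)-exo-trig mode. No stereocentre survives: the three centres of 11 vanish on aromatisation and the E-olefin is not involved. The step needs chemoselectivity for the C6→C1 closure: the styryl group leaves C1 without a second enolisable neighbour, so this is the only six-membered aldol mode, the basic medium suppresses the acid-promoted O-cyclisation to a 4-pyranone, and oxa-Michael or C-Michael adducts at the styryl β-carbon can revert whereas aromatisation cannot. Dilution and exclusion of oxygen guard against intermolecular Michael addition and oxidation of the electron-rich stilbene resorcinol.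

Step 6
Reactants: 12 (E)-2,4-bis[4-(benzyloxy)benzyl]-5-[2-(3-methoxyphenyl)ethenyl]benzene-1,3-diol
Product: 13 2,6-bis[4-(benzyloxy)benzyl]-3-methoxy-5-[(E)-2-(3-methoxyphenyl)ethenyl]phenol
Conditions: MeI (1.05 equiv), K2CO3 (1.1 equiv), acetone, rt
Reagents that add atoms: iodomethane, CI
Why: Williamson etherification with limiting base and electrophile should favour the C3 hydroxyl, which has one ortho substituent and is the more acidic and accessible, over the C5 hydroxyl flanked by two benzyl groups.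

Step 7
Reactants: 13 2,6-bis[4-(benzyloxy)benzyl]-3-methoxy-5-[(E)-2-(3-methoxyphenyl)ethenyl]phenol
Product: 15 2,6-bis(4-hydroxybenzyl)-3-methoxy-5-[2-(3-methoxyphenyl)ethyl]phenol, via bibenzyl bis(benzyl ether) 14 (not isolated)
Conditions: H2 (1 atm), 10% Pd/C, EtOAc/MeOH, rt
Reagents that add atoms: none
Why: Heterogeneous catalytic hydrogenation saturates the stilbene double bond and hydrogenolyses both aryl benzyl ethers in one operation, while the diarylmethane C–C bonds, the methyl ethers and the arenes are inert under these conditions.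

**Compound list**

1 | acetylacetone (pentane-2,4-dione) | CC(=O)CC(C)=O | starting material
2 | 4-(benzyloxy)benzyl bromide | BrCc1ccc(OCc2ccccc2)cc1 | starting material
3 | 3-[4-(benzyloxy)benzyl]pentane-2,4-dione | CC(=O)C(Cc1ccc(OCc2ccccc2)cc1)C(C)=O | intermediate
4 | dilithium 1,3-dianion of 3 (C3 and one methyl deprotonated, drawn as the bis-enolate, enolate geometry undefined) | [Li+].[Li+].C=C([O-])C(Cc1ccc(OCc2ccccc2)cc1)=C(C)[O-] | intermediate
5 | 3-[4-(benzyloxy)benzyl]-6-[4-(benzyloxy)phenyl]hexane-2,4-dione (racemic, C3 epimerisable) | CC(=O)C(Cc1ccc(OCc2ccccc2)cc1)C(=O)CCc1ccc(OCc2ccccc2)cc1 | intermediate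
6 | (E)-3-methoxycinnamic acid | COc1cccc(/C=C/C(=O)O)c1 | starting material
7 | (E)-1-(1H-imidazol-1-yl)-3-(3-methoxyphenyl)prop-2-en-1-one | COc1cccc(/C=C/C(=O)n2ccnc2)c1 | intermediate
8 | (E)-N-methoxy-3-(3-methoxyphenyl)-N-methylprop-2-enamide | COc1cccc(/C=C/C(=O)N(C)OC)c1 | intermediate
9 | dilithium 1,3-dianion of 5 (C3 and the C1 methyl deprotonated, drawn as the bis-enolate, enolate geometry undefined) | [Li+].[Li+].C=C([O-])C(Cc1ccc(OCc2ccccc2)cc1)=C([O-])CCc1ccc(OCc2ccccc2)cc1 | intermediate
10 | (E)-9-[4-(benzyloxy)phenyl]-6-[4-(benzyloxy)benzyl]-1-(3-methoxyphenyl)non-1-ene-3,5,7-trione (racemic at chain C6, largely enolised) | COc1cccc(/C=C/C(=O)CC(=O)C(Cc2ccc(OCc3ccccc3)cc2)C(=O)CCc2ccc(OCc3ccccc3)cc2)c1 | intermediate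
11 | 2,4-bis[4-(benzyloxy)benzyl]-5-hydroxy-5-[(E)-2-(3-methoxyphenyl)ethenyl]cyclohexane-1,3-dione (mixture of diastereomers, all centres transient) | COc1cccc(/C=C/C2(O)CC(=O)C(Cc3ccc(OCc4ccccc4)cc3)C(=O)C2Cc2ccc(OCc3ccccc3)cc2)c1 | intermediate
12 | (E)-2,4-bis[4-(benzyloxy)benzyl]-5-[2-(3-methoxyphenyl)ethenyl]benzene-1,3-diol | COc1cccc(/C=C/c2cc(O)c(Cc3ccc(OCc4ccccc4)cc3)c(O)c2Cc2ccc(OCc3ccccc3)cc2)c1 | intermediate
13 | 2,6-bis[4-(benzyloxy)benzyl]-3-methoxy-5-[(E)-2-(3-methoxyphenyl)ethenyl]phenol | COc1cccc(/C=C/c2cc(OC)c(Cc3ccc(OCc4ccccc4)cc3)c(O)c2Cc2ccc(OCc3ccccc3)cc2)c1 | intermediate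
14 | 2,6-bis[4-(benzyloxy)benzyl]-3-methoxy-5-[2-(3-methoxyphenyl)ethyl]phenol | COc1cccc(CCc2cc(OC)c(Cc3ccc(OCc4ccccc4)cc3)c(O)c2Cc2ccc(OCc3ccccc3)cc2)c1 | intermediate
15 | 2,6-bis(4-hydroxybenzyl)-3-methoxy-5-[2-(3-methoxyphenyl)ethyl]phenol (CNP0201265.0, achiral) | COc1cccc(CCc2cc(OC)c(Cc3ccc(O)cc3)c(O)c2Cc2ccc(O)cc2)c1 | target

**Step count and risks**

Total steps: 7. Longest linear sequence: 6 steps (steps 1, 2, 4, 5, 6, 7; step 3 is a one-step branch).

Steps most likely to fail:

1. Step 5. The doubly enolised triketone may close only slowly, because the nucleophilic C6 is activated by one carbonyl only. Hydroxide-induced retro-Claisen fragmentation of the 2-benzyl-1,3-diketone unit, or intermolecular Michael addition, could then overtake ring formation.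
   Fallback, setting out from 3 and 8 and coming back at 15: the second benzyl group is carried at the ketone oxidation level so that C6 becomes a 1,3-diketone methylene.
   - Dianion 4 of 3 is aroylated with methyl 4-(benzyloxy)benzoate (LDA 3.1 equiv, THF) to give 1-[4-(benzyloxy)phenyl]-4-[4-(benzyloxy)benzyl]hexane-1,3,5-trione F1.
   - The trianion of F1 (LDA 3.3 equiv) is acylated at its terminal methyl with 8 to give (E)-1-[4-(benzyloxy)phenyl]-4-[4-(benzyloxy)benzyl]-9-(3-methoxyphenyl)non-8-ene-1,3,5,7-tetrone F2.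
   - Mild aqueous base at rt should close the same C6–C1 bond, as in the known cyclisation of 1,3,5,7-tetraketones to acylresorcinols. The cinnamoyl carbonyl is a better electrophile than the electron-rich aroyl carbonyl, so the product should be [4-(benzyloxy)phenyl]{3-[4-(benzyloxy)benzyl]-2,4-dihydroxy-6-[(E)-2-(3-methoxyphenyl)ethenyl]phenyl}methanone F3.
   - MeI/K2CO3 should methylate only the non-chelated hydroxyl para to the ketone, giving [4-(benzyloxy)phenyl]{3-[4-(benzyloxy)benzyl]-2-hydroxy-4-methoxy-6-[(E)-2-(3-methoxyphenyl)ethenyl]phenyl}methanone F4.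
   - Hydrogenation of F4 (H2, Pd/C, EtOH/AcOH, cat. HCl) saturates the olefin, removes both benzyl ethers and hydrogenolyses the diaryl ketone to CH2, giving 15.

2. Step 6. The methylation may discriminate too little between the two phenolic hydroxyls, or run on to the dimethyl ether.
   Fallback, setting out from 12 and coming back at 15: the steric bias is amplified with a bulky silyl group and the hindered oxygen is capped with a group that the last step removes.
   - TIPSCl/imidazole/DMF should silylate only the C3 hydroxyl, giving (E)-2,6-bis[4-(benzyloxy)benzyl]-5-[2-(3-methoxyphenyl)ethenyl]-3-[(triisopropylsilyl)oxy]phenol F5.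
   - NaH/BnBr/DMF benzylates the hindered C5 hydroxyl to give the tris(benzyl ether) silyl ether F6.
   - TBAF/THF frees the C3 hydroxyl, giving (E)-3-(benzyloxy)-2,4-bis[4-(benzyloxy)benzyl]-5-[2-(3-methoxyphenyl)ethenyl]phenol F7.
   - MeI/K2CO3 gives the C3 methyl ether of the tris(benzyl ether) F8.
   - The conditions of step 7 applied to F8 remove three benzyl groups and saturate the olefin, giving 15.

3. Step 4. Conjugate addition of the dianion to the cinnamoyl amide, or proton transfer between the triketone formed and unreacted dianion, may erode the acyl transfer.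
   Fallback, setting out from 5 and coming back at 10: the C–C bond is made at the aldehyde oxidation level. Dianion 9 is added to (E)-3-methoxycinnamaldehyde (THF, −78 °C), which should react 1,2 only, to give (E)-9-[4-(benzyloxy)phenyl]-6-[4-(benzyloxy)benzyl]-3-hydroxy-1-(3-methoxyphenyl)non-1-ene-5,7-dione F9. Selective oxidation of the allylic alcohol with MnO2 (CH2Cl2, rt) then gives 10.

**Further compounds**

F1 | step 5 | 1-[4-(benzyloxy)phenyl]-4-[4-(benzyloxy)benzyl]hexane-1,3,5-trione (racemic, enolised) | CC(=O)C(Cc1ccc(OCc2ccccc2)cc1)C(=O)CC(=O)c1ccc(OCc2ccccc2)cc1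
F2 | step 5 | (E)-1-[4-(benzyloxy)phenyl]-4-[4-(benzyloxy)benzyl]-9-(3-methoxyphenyl)non-8-ene-1,3,5,7-tetrone (racemic, enolised) | COc1cccc(/C=C/C(=O)CC(=O)C(Cc2ccc(OCc3ccccc3)cc2)C(=O)CC(=O)c2ccc(OCc3ccccc3)cc2)c1
F3 | step 5 | [4-(benzyloxy)phenyl]{3-[4-(benzyloxy)benzyl]-2,4-dihydroxy-6-[(E)-2-(3-methoxyphenyl)ethenyl]phenyl}methanone | COc1cccc(/C=C/c2cc(O)c(Cc3ccc(OCc4ccccc4)cc3)c(O)c2C(=O)c2ccc(OCc3ccccc3)cc2)c1
F4 | step 5 | [4-(benzyloxy)phenyl]{3-[4-(benzyloxy)benzyl]-2-hydroxy-4-methoxy-6-[(E)-2-(3-methoxyphenyl)ethenyl]phenyl}methanone | COc1cccc(/C=C/c2cc(OC)c(Cc3ccc(OCc4ccccc4)cc3)c(O)c2C(=O)c2ccc(OCc3ccccc3)cc2)c1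
F5 | step 6 | (E)-2,6-bis[4-(benzyloxy)benzyl]-5-[2-(3-methoxyphenyl)ethenyl]-3-[(triisopropylsilyl)oxy]phenol | COc1cccc(/C=C/c2cc(O[Si](C(C)C)(C(C)C)C(C)C)c(Cc3ccc(OCc4ccccc4)cc3)c(O)c2Cc2ccc(OCc3ccccc3)cc2)c1
F6 | step 6 | (E)-{3-(benzyloxy)-2,4-bis[4-(benzyloxy)benzyl]-5-[2-(3-methoxyphenyl)ethenyl]phenoxy}triisopropylsilane | COc1cccc(/C=C/c2cc(O[Si](C(C)C)(C(C)C)C(C)C)c(Cc3ccc(OCc4ccccc4)cc3)c(OCc3ccccc3)c2Cc2ccc(OCc3ccccc3)cc2)c1
F7 | step 6 | (E)-3-(benzyloxy)-2,4-bis[4-(benzyloxy)benzyl]-5-[2-(3-methoxyphenyl)ethenyl]phenol | COc1cccc(/C=C/c2cc(O)c(Cc3ccc(OCc4ccccc4)cc3)c(OCc3ccccc3)c2Cc2ccc(OCc3ccccc3)cc2)c1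
F8 | step 6 | (E)-2-(benzyloxy)-1,3-bis[4-(benzyloxy)benzyl]-4-methoxy-6-[2-(3-methoxyphenyl)ethenyl]benzene | COc1cccc(/C=C/c2cc(OC)c(Cc3ccc(OCc4ccccc4)cc3)c(OCc3ccccc3)c2Cc2ccc(OCc3ccccc3)cc2)c1
F9 | step 4 | (E)-9-[4-(benzyloxy)phenyl]-6-[4-(benzyloxy)benzyl]-3-hydroxy-1-(3-methoxyphenyl)non-1-ene-5,7-dione (mixture of diastereomers) | COc1cccc(/C=C/C(O)CC(=O)C(Cc2ccc(OCc3ccccc3)cc2)C(=O)CCc2ccc(OCc3ccccc3)cc2)c1
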